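A direct plan would iodinate 2,4,6-trimethoxytoluene A1 to 3-iodo-2,4,6-trimethoxytoluene A2, lithiate a second portion of A1, let the aryllithium add to a carbonyl ligand of Cr(CO)6 A3, pass the aroyl group so formed from the metal of A3 under palladium catalysis onto A2 to give 2,2',4,4',6,6'-hexamethoxy-3,3'-dimethylbenzophenone A4, and then cleave two of the six methyl ethers of A4 with a chelating boron Lewis acid.
Its weakest steps would be: (1) the carbonylative aryl–CO–aryl union to A4, which would rest on an untested acyl transfer and would have to deliver a ketone with four ortho substituents;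
(2) the twofold demethylation of A4, which would have to pick on each ring one of two ortho-methoxy groups that both lie within reach of the chelated boron and differ only by the neighbouring methyl group, so that regioisomers, over-cleavage and xanthone formation would be expected;
(3) the carrying in of six O-methyl groups so that two can be taken off again, which would leave the one real question of the target, which oxygen stays free, to the last step.

The target is read as two polyketide-type rings (C1–C6 and C1'–C6') around a ketone: on each ring C2 (free OH, next to the C3 methyl) is taken as a former ester carbon, C4 as a methyl enol ether carbon and C6 as the β-carbon of an ynone.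
Cutting the ring bonds C1–C2 and C1'–C2' (twofold Claisen) and the C6–OMe and C6'–OMe bonds (twofold oxa-Michael) leads to an open-chain C13 diynone diester that is an isomer of the target; it should come from an allylic bromide (made from methyl 2-methylacetoacetate) and penta-1,4-diyn-3-ol by copper-catalysed coupling and oxidation.
Both benzene rings close last and in the same operation, around a carbonyl group that is already in place; no aryl–carbonyl bond is made, no ether is cleaved, and each oxygen function is fixed by the oxidation level of the chain carbon that carries it, so no choice between two ortho oxygens arises.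

Key step: step 5

Remark: the double-bond geometries written for 5 and 7–9 are the expected ones; they equilibrate through the dienolates in step 5 and do not bear on the outcome.

Step 1
Reactants: 1 methyl 2-methyl-3-oxobutanoate (methyl 2-methylacetoacetate)
Product: 3 methyl 4-bromo-2-methyl-3-oxobutanoate, via 2-bromo keto ester 2 (not isolated)
Conditions: Br2 (1.0 equiv), CHCl3, 0 °C to rt, 24 h, closed flask
Reagents that add atoms: bromine, BrBr
Why: α-Bromination of the β-keto ester should first give the tertiary 2-bromide 2, which the hydrogen bromide kept in solution isomerises by bromine transfer through the enol to the more stable primary 4-bromide (the known 2-bromo to 4-bromo migration of 3-oxo esters); C2 stays racemic and loses its stereocentre in step 2.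

Step 2
Reactants: 3 methyl 4-bromo-2-methyl-3-oxobutanoate
Product: 5 methyl (2E)-4-bromo-3-methoxy-2-methylbut-2-enoate, via dimethyl ketal 4 (not isolated)
Conditions: HC(OMe)3 (1.5 equiv), H2SO4 (2 mol %), MeOH, rt, 16 h; then TsOH (2 mol %), toluene, 80 °C, MeOH distilled off
Reagents that add atoms: trimethyl orthoformate, COC(OC)OC
Why: Orthoformate ketalisation followed by acid-catalysed loss of methanol (enol ether formation, as for 4-halo-3-methoxybut-2-enoates) should eliminate toward C2 to give the ester-conjugated enol ether, with the ester and the CH2Br group cis as the later Claisen closure needs; the temperature is held at 80 °C because the bromo ester would close to a tetronate on stronger heating.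

Step 3
Reactants: 5 methyl (2E)-4-bromo-3-methoxy-2-methylbut-2-enoate (2.2 equiv); 6 penta-1,4-diyn-3-ol
Product: 7 dimethyl (2E,11E)-7-hydroxy-3,11-dimethoxy-2,12-dimethyltrideca-2,11-diene-5,8-diynedioate
Conditions: CuI (20 mol %), NaI (20 mol %), K2CO3 (2.5 equiv), DMF, rt, 16 h, argon
Reagents that add atoms: none
Why: Copper-catalysed alkylation of the two terminal alkyne carbons by the allylic bromide (copper acetylide SN2 coupling to skipped enynes) should take place at the primary CH2Br because the other allylic terminus, C2, is fully substituted, while carbonate is too weak a base to isomerise the skipped CH2 groups; C7 carries two identical arms and is no stereocentre.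

Step 4
Reactants: 7 dimethyl (2E,11E)-7-hydroxy-3,11-dimethoxy-2,12-dimethyltrideca-2,11-diene-5,8-diynedioate
Product: 8 dimethyl (2E,11E)-3,11-dimethoxy-2,12-dimethyl-7-oxotrideca-2,11-diene-5,8-diynedioate
Conditions: MnO2 (activated, 15 equiv), CH2Cl2, 0 °C to rt, 2 h; filtered through Celite, used at once
Reagents that add atoms: none
Why: MnO2 oxidation of the doubly propargylic carbinol to the dialkynyl ketone is selective for this activated alcohol and runs under neutral, heterogeneous conditions, which the base-sensitive CH2 groups between alkyne and enol ether and the enol ethers themselves should survive.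

Step 5
Reactants: 8 dimethyl (2E,11E)-3,11-dimethoxy-2,12-dimethyl-7-oxotrideca-2,11-diene-5,8-diynedioate
Product: 10 2,2'-dihydroxy-4,4',6,6'-tetramethoxy-3,3'-dimethylbenzophenone, via bis(β-methoxyenone) diester 9 (not isolated)
Conditions: MeOH (3 equiv), NaOMe (10 mol %), THF, −20 °C, 1 h; then KOt-Bu (6 equiv), −20 °C to rt, 3 h; 1 M aq HCl, 0 °C
Reagents that add atoms: methanol, CO
Why: Methoxide adds to the β-carbons C5 and C9 of the two ynone units (oxa-Michael addition, as known for dialkynyl ketones) to give the bis(β-methoxyenone) 9, which fixes the C6 and C6' methoxy groups of the target. tert-Butoxide then removes the doubly vinylogous protons at C4 and C10, and each dienolate attacks through its ketone α-carbon (C6, C8) the ester carbon of its own arm (C1, C13); loss of methoxide and enolisation give the two phenoxide rings, so the former ester carbons become C2–OH and C2'–OH. The closest known reaction type is the biomimetic Claisen (Dieckmann-type) cyclisation of 3,5,7-trioxygenated heptanoate chains to acylphloroglucinols. Both rings close in the 6-(enolexo)-exo-trig mode, and no stereocentre is formed. The step needs the Claisen fold to win over addition of the C4 carbanion to the other enone (a six-membered carbocycle around C7) and over oxygen cyclisation to a 4-pyranone or a chromone: the C2 and C12 methyl groups make the alternative aldol fold onto C7 end in a quaternary, non-aromatisable and reversible adduct, water is excluded, and the excess of strong base keeps both arms deprotonated, so that C5 and C9 sit next to carbanionic centres and no longer act as acceptors.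

Compound list
1 | methyl 2-methyl-3-oxobutanoate (methyl 2-methylacetoacetate, racemic) | COC(=O)C(C)C(C)=O | starting material
2 | methyl 2-bromo-2-methyl-3-oxobutanoate (racemic, not isolated) | COC(=O)C(C)(Br)C(C)=O | intermediate
3 | methyl 4-bromo-2-methyl-3-oxobutanoate (racemic) | COC(=O)C(C)C(=O)CBr | intermediate
4 | methyl 4-bromo-3,3-dimethoxy-2-methylbutanoate (racemic, not isolated) | COC(=O)C(C)C(OC)(OC)CBr | intermediate
5 | methyl (2E)-4-bromo-3-methoxy-2-methylbut-2-enoate | COC(=O)/C(C)=C(/OC)CBr | intermediate
6 | penta-1,4-diyn-3-ol | C#CC(O)C#C | starting material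
7 | dimethyl (2E,11E)-7-hydroxy-3,11-dimethoxy-2,12-dimethyltrideca-2,11-diene-5,8-diynedioate (achiral) | COC(=O)/C(C)=C(/OC)CC#CC(O)C#CC/C(OC)=C(C)\C(=O)OC | intermediate
8 | dimethyl (2E,11E)-3,11-dimethoxy-2,12-dimethyl-7-oxotrideca-2,11-diene-5,8-diynedioate | COC(=O)/C(C)=C(/OC)CC#CC(=O)C#CC/C(OC)=C(C)\C(=O)OC | intermediate
9 | dimethyl (2E,5E,8E,11E)-3,5,9,11-tetramethoxy-2,12-dimethyl-7-oxotrideca-2,5,8,11-tetraenedioate (not isolated) | COC(=O)/C(C)=C(/OC)C/C(OC)=C\C(=O)/C=C(OC)\C/C(OC)=C(C)\C(=O)OC | intermediate
10 | 2,2'-dihydroxy-4,4',6,6'-tetramethoxy-3,3'-dimethylbenzophenone (achiral) | COc1cc(OC)c(C(=O)c2c(OC)cc(OC)c(C)c2O)c(O)c1C | target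

Total step count: 5. Longest linear sequence: 5 steps (1 to 10; compound 6 enters in step 3).

Steps most likely to fail

Step 5. The ring closure may take the wrong fold. The C4 (or C10) carbanion of one arm may add to the methoxy-bearing β-carbon of the other enone and expel methoxide, which would close a six-membered carbocycle around the ketone carbon C7. Oxygen may also close a 4-pyranone if water is present, or a chromone if the second arm is reprotonated after the first ring has formed. The fallback builds the rings one after the other, so that no second enone is present when a ring closes; it sets out from 5 and comes back at 10. Copper-catalysed coupling of 5 with prop-2-yn-1-ol (CuI, NaI, K2CO3, DMF) should give methyl (2E)-7-hydroxy-3-methoxy-2-methylhept-2-en-5-ynoate F1, and MnO2 should oxidise F1 to methyl (2E)-3-methoxy-2-methyl-7-oxohept-2-en-5-ynoate F2. Methanol with NaOMe and then KOt-Bu should convert F2 into methyl (2E,5E)-3,5-dimethoxy-2-methyl-7-oxohepta-2,5-dienoate F3, which should close by the same Claisen fold to 2-hydroxy-4,6-dimethoxy-3-methylbenzaldehyde F4, ring A. NaH and MOMCl should turn F4 into 4,6-dimethoxy-2-(methoxymethoxy)-3-methylbenzaldehyde F5, and HC≡CMgBr should add to F5 to give 1-[4,6-dimethoxy-2-(methoxymethoxy)-3-methylphenyl]prop-2-yn-1-ol F6. A second copper-catalysed coupling of F6 with 5 should give methyl (2E)-7-[4,6-dimethoxy-2-(methoxymethoxy)-3-methylphenyl]-7-hydroxy-3-methoxy-2-methylhept-2-en-5-ynoate F7, and MnO2 should oxidise F7 to methyl (2E)-7-[4,6-dimethoxy-2-(methoxymethoxy)-3-methylphenyl]-3-methoxy-2-methyl-7-oxohept-2-en-5-ynoate F8. Methanol with NaOMe and then KOt-Bu should lead from F8 through methyl (2E,5E)-7-[4,6-dimethoxy-2-(methoxymethoxy)-3-methylphenyl]-3,5-dimethoxy-2-methyl-7-oxohepta-2,5-dienoate F9 to [4,6-dimethoxy-2-(methoxymethoxy)-3-methylphenyl](2-hydroxy-4,6-dimethoxy-3-methylphenyl)methanone F10; in F9 the other side of the ketone is an aromatic ring and the phenol is masked, so neither the carbocyclic fold nor chromone closure is open. HCl in MeOH should remove the acetal of F10 and give 10.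

Step 3. The skipped enyne units may isomerise to allenes under the basic coupling conditions, the carbinol may be O-alkylated, or bromide 5 may be lost to carbonate before it couples. The fallback replaces the basic copper acetylide alkylation by a neutral palladium-catalysed Stille coupling; it sets out from 6 and comes back at 7. Heating 6 with Bu3SnOMe (2.1 equiv, 60 °C) should give 1,5-bis(tributylstannyl)penta-1,4-diyn-3-ol F11, and F11 should couple with 5 under Pd2(dba)3 and P(2-furyl)3 in THF at 50 °C to give 7.

Step 1. The migration of bromine from C2 to C4 may stay incomplete, or a second bromination may set in, so that mixtures of 2-bromide, 4-bromide and dibromides result. The fallback forms the enol ether first and brominates it by a radical path; it sets out from 1, replaces steps 1 and 2, and comes back at 5. HC(OMe)3 with H2SO4 in MeOH, then TsOH in toluene, should give methyl (2E)-3-methoxy-2-methylbut-2-enoate F12, and Wohl–Ziegler bromination of F12 with NBS and AIBN in PhCF3 at 80 °C should give 5.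

Further compounds
F1 | step 5 | methyl (2E)-7-hydroxy-3-methoxy-2-methylhept-2-en-5-ynoate | COC(=O)/C(C)=C(/OC)CC#CCO
F2 | step 5 | methyl (2E)-3-methoxy-2-methyl-7-oxohept-2-en-5-ynoate | COC(=O)/C(C)=C(/OC)CC#CC=O
F3 | step 5 | methyl (2E,5E)-3,5-dimethoxy-2-methyl-7-oxohepta-2,5-dienoate | COC(=O)/C(C)=C(/OC)C/C(OC)=C\C=O
F4 | step 5 | 2-hydroxy-4,6-dimethoxy-3-methylbenzaldehyde | COc1cc(OC)c(C=O)c(O)c1C
F5 | step 5 | 4,6-dimethoxy-2-(methoxymethoxy)-3-methylbenzaldehyde | COCOc1c(C)c(OC)cc(OC)c1C=O
F6 | step 5 | 1-[4,6-dimethoxy-2-(methoxymethoxy)-3-methylphenyl]prop-2-yn-1-ol (racemic) | COCOc1c(C)c(OC)cc(OC)c1C(O)C#C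
F7 | step 5 | methyl (2E)-7-[4,6-dimethoxy-2-(methoxymethoxy)-3-methylphenyl]-7-hydroxy-3-methoxy-2-methylhept-2-en-5-ynoate (racemic) | COC(=O)/C(C)=C(/OC)CC#CC(O)c1c(OCOC)c(C)c(OC)cc1OC
F8 | step 5 | methyl (2E)-7-[4,6-dimethoxy-2-(methoxymethoxy)-3-methylphenyl]-3-methoxy-2-methyl-7-oxohept-2-en-5-ynoate | COC(=O)/C(C)=C(/OC)CC#CC(=O)c1c(OCOC)c(C)c(OC)cc1OC
F9 | step 5 | methyl (2E,5E)-7-[4,6-dimethoxy-2-(methoxymethoxy)-3-methylphenyl]-3,5-dimethoxy-2-methyl-7-oxohepta-2,5-dienoate | COC(=O)/C(C)=C(/OC)C/C(OC)=C\C(=O)c1c(OCOC)c(C)c(OC)cc1OC
F10 | step 5 | [4,6-dimethoxy-2-(methoxymethoxy)-3-methylphenyl](2-hydroxy-4,6-dimethoxy-3-methylphenyl)methanone | COCOc1c(C)c(OC)cc(OC)c1C(=O)c1c(O)c(C)c(OC)cc1OC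
F11 | step 3 | 1,5-bis(tributylstannyl)penta-1,4-diyn-3-ol | CCCC[Sn](CCCC)(CCCC)C#CC(O)C#C[Sn](CCCC)(CCCC)CCCC
F12 | step 1 | methyl (2E)-3-methoxy-2-methylbut-2-enoate | COC(=O)/C(C)=C(C)/OC
A1 | direct plan | 2,4,6-trimethoxytoluene | COc1cc(OC)c(C)c(OC)c1
A2 | direct plan | 3-iodo-2,4,6-trimethoxytoluene | COc1cc(OC)c(I)c(OC)c1C
A3 | direct plan | hexacarbonylchromium, Cr(CO)6 | [Cr].[C-]#[O+].[C-]#[O+].[C-]#[O+].[C-]#[O+].[C-]#[O+].[C-]#[O+]
A4 | direct plan | 2,2',4,4',6,6'-hexamethoxy-3,3'-dimethylbenzophenone | COc1cc(OC)c(C(=O)c2c(OC)cc(OC)c(C)c2OC)c(OC)c1C
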